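All constants are assumed; no experiment stands behind them.

In a one-step reversible world, a flask given enough time stands where its equilibrium lies, so we ask first whether time is enough and then where that point is.

    substrate + coupling partner ⇌ product + by-product (K1 = 2.1, k1 = 0.13 L mol⁻¹ s⁻¹)

substrate 0.30 M; coupling partner 0.180 M; time 6.0 h

- the reaction counts as stopped when no species that holds the substrate changes by six tenths of a point or more over the second half of the time
- run time (flask): 6.0 h

- why nothing more happens at 6.0 h, or that something still does (it is still moving / the coupling partner has run out first / forward and back rates have come level / all of the substrate has reacted)
- part of the substrate gone at 6.0 h
- the product standing at 6.0 h, as a percentage of the substrate charged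
- amount of product if the flask were left three thousand times as long, in percent of the substrate charged

We turn the settings by hand, one after the other. Time comes first: by the forward step alone, at the charged [coupling partner], substrate has a lifetime of 0.712 min. Because that is far shorter than the 6.0 h run, we expect time to change nothing. Coupling partner comes next: it is the limiting reagent, and its charge allows 60.0 % of product. But the step runs back, so we carry the equilibrium extent: the [product] x at which x squared, divided by (charged [substrate] − x) and (charged [coupling partner] − x), equals 2.1. Here it is 0.131 M, or 43.8 % of the substrate, less than that cap. With the constant and the substrate held, more coupling partner raises x. Substrate comes last: with the constant and the coupling partner held, more of it also raises x, but x then stands against a larger charge, so the percentage falls.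

The forecast says forward and back rates have come level, with 43.8 % conversion, 43.8 % product and 43.8 % after the long wait, since “waiting longer changes nothing under the given rate law”.

The flask gives 43.8 % conversion, 43.8 % product and 43.8 % after the long wait: forward and back rates have come level. Moved up or down by one common factor, the settings shift the product in this order: coupling partner (7.9 points), then substrate (7.9 points), then time (under 0.05 points); with 0.151 M of coupling partner it has moved by 5 points, so a run at that charge parts from the forecast's 43.8 % by that much. The extent also gives what remains of the coupling partner, 27.0 % of its charge, and the flask holds 27 %.

For the neighbouring flask with 0.075 M of substrate, the coupling partner as before, the same extent gives 0.0604 M, or 80.5 % of its substrate. Computed, that neighbouring flask gives 80.6 % product.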